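Locants follow flavone numbering (O1, C2, C3, C4, C4a–C8a; ring B C1'–C6'). C9 is the CH2 on C3, C10 the oxygen-bearing carbon of ring D, and C11 the carbon attached to C10. "Oxepinoflavone" means the flavone whose C3 and 2'-oxygen are bridged as C3–C9–C10–O–C2'. Compound numbers are those of the steps and of the compound list.

## Analysis of the target

Compound 24 is a tetracyclic flavone. Ring A (C4a–C8a) carries 5-OH, 7-OMe and an (E)-3-methylbut-1-enyl chain at C6; ring C is the γ-pyranone; ring B has a free 4'-OH; ring D is a seven-membered oxepine made of C2, C3, C9, C10, the ether oxygen, C2' and C1'. The only stereocentre is C10 (R), which bears the ring oxygen, C9H2 and the tertiary carbinol C11. It has no stereogenic neighbour to relay from, so a chiral reagent or catalyst must set it; the E geometry of the side-chain alkene is the only other stereo-element. Sensitive functions are the two phenols (5-OH chelated to C4=O, 4'-OH making ring B very electron-rich), the tertiary alcohol (ionises in acid), the styrene-like side-chain alkene (lost under hydrogenation, metathesis or strong acid) and the pyranone (opened at C2 by hard nucleophiles). The hard parts are the medium ring across the twisted C2–C1' bond, the aryl ether to a hindered secondary carbon, the differentiation of three phenolic oxygens, and substitution at C6 rather than C8 or ring B. The strategy rests on one feature: C9–C10 is the only C–C bond of ring D in which neither atom is an aromatic-ring atom, and C10 carries both the ether oxygen and C11. With C11 at the carboxyl level and a C9=C10 double bond, ring D is a cyclic 2-aryloxyacrylate, which metathesis can close and asymmetric hydrogenation can convert into the stereocentre.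

## Retrosynthetic reasoning

**24 ⇒ 21 + 22 (C6–alkenyl bond).** The side chain is cut first because its alkene would not survive the hydrogenation of C9=C10, the metathesis catalyst or the Lewis-acid deprotection. A palladium cross-coupling of the 6-iodide 21 with the E-alkenylboronate 22 transfers the geometry unchanged. The 4'-acetate of the coupled product 23 is cleaved in the same pot.

**21 ⇒ 20 ⇒ 19 (C6–I bond, then the 4'-acetate).** Iodination ortho to the free, chelated 5-OH puts the halogen at C6. Ring B of 19 is a free resorcinol-type ring and would compete, so its 4'-OH is first acetylated (20). The 5-OH and the tertiary alcohol do not react under those conditions.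

**19 ⇒ 18 (the two C11–CH3 bonds).** The carbinol is cut back to the methyl ester 18, to be made by double addition of a methyl Grignard reagent. The phenols are left free on purpose: as magnesium phenoxides they make the pyranone an electron-rich, unreactive vinylogous carboxylate.

**18 ⇒ 16, through 17 (O–CH3 at C5, O–benzyl at C4', ester O–CH3).** Both ether cleavages are assigned to one boron trihalide treatment of acid 16, followed by esterification of the resulting dihydroxy acid 17. This is placed before the tertiary alcohol exists, because that alcohol would ionise under the same Lewis acid.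

**16 ⇒ 15 ⇒ 14 (C9–H and C10–H; ester hydrolysis).** The stereocentre is traced to the trisubstituted alkene of acid 15. A carboxylate-directed asymmetric hydrogenation needs the free acid, hence the saponification of ester 14. The ring fixes the alkene geometry, so only face selectivity has to be controlled.

**14 ⇒ 13 (C9=C10, ring D).** The ring is opened at the double bond to the diene 13, which carries a vinyl group on C3 and a 2-aryloxyacrylate on the 2'-oxygen. The forward reaction must select between three C=C bonds and favour ring closure over dimerisation.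

**13 ⇒ 10 + 11 (O–C10 bond).** The aryl ether is cut on the alkyl side, so that it is made by alkylating phenol 10 with the dibromo ester 11 and eliminating HBr from the bromo ester 12. No substitution on ring B is then needed anywhere in the route.

**10 ⇒ 9 ⇒ 8 (C3–C9 bond, then the 2'-O acetal).** The vinyl group comes from the 3-iodide 8 by coupling with a vinyl tin reagent. The methoxymethyl group of 9 is removed only afterwards, so that no free phenol sits beside the palladium intermediate.

**8 ⇒ 7 (O1–C2 and C3–I).** The pyranone and its iodine come together from ynone 7 by iodocyclisation. A ring A methoxy oxygen closes onto the alkyne and loses its methyl group, which also leaves the 5- and 7-oxygens as methyl ethers.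

**7 ⇒ 4 + 6 (C3–C4 bond).** The ynone is cut between the alkyne and the carbonyl into alkyne 4 and acid chloride 6, to be joined by a palladium/copper acylation of the terminal alkyne.

**4 ⇒ 3 ⇒ 2 ⇒ 1, and 6 ⇒ 5.** The alkyne is the one-carbon homologue of aldehyde 3. Its two ethers are placed in turn on 1, the benzyl group first at the unchelated 4-OH (2), then the acetal at the 2-OH. The acid chloride comes from acid 5.

## Alternatives that were turned down

**Alternative 1: ring switch from a dihydrofuran, ended by fluoride displacement.**
- Disconnection: O1–C2 and O–C2' are cut together, giving the ketone A2, whose ring oxygen and C5 are the future ring D oxygen and C10 (already R).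
- Key step: with Cs2CO3 in hot DMSO a ring A phenoxide adds to C2 of the dihydrofuran and expels the ring oxygen as the C10 alkoxide, closing ring C. That alkoxide then displaces the 2'-fluoride and closes ring D, giving A1.
- For: two rings form in one operation, the configuration arrives with the building block, and the tertiary alcohol is present from the start. On step count and on certainty of configuration it is stronger than the chosen route.
- Against: the fluoride at C2' is activated only by the pyranone at C1'. At the moment of substitution that pyranone carries the 5-phenoxide, whose charge flows into C4=O and on to C2 and weakens it as an acceptor. The nucleophile is a hindered secondary alkoxide that must close a seven-membered ring, and the first stage is reversible because the alkoxide can re-add to C2. A1 still lacks the C6 chain, so the iodination and coupling endgame is not saved.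
- Comparison: the chosen strategy gives up step economy. In return the aryl ether is made by ordinary phenoxide alkylation, and ring D closes by C=C formation away from both arenes, a reaction type with direct precedent on 2-alkoxyacrylates.

**Alternative 2: rhodium C–H annulation of a salicylaldehyde with an alkyne.**
- Disconnection: C3–C4 and O1–C2 of ring C, giving salicylaldehyde A5 and the chiral alkyne A4.
- Key step: [Cp*RhCl2]2 with Cu(OAc)2 activates the aldehyde C–H bond under direction of the phenoxide, the alkyne inserts into the acyl–rhodium bond, and C–O reductive elimination gives chromone A3. Copper reoxidises the rhodium.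
- For: it is the most convergent assembly of rings A, B and C. The diol of A4 can come from an asymmetric dihydroxylation of a prenyl group, so the configuration is reliable. Insertion should place the aryl-bearing alkyne carbon next to oxygen, as required. On convergence and stereochemical certainty it is at least as strong as the chosen route.
- Against: ring D is still open in A3. Closing it needs acetonide removal and the same weakly activated fluoride displacement by a hindered secondary alkoxide. The acyl–rhodium intermediate of an electron-rich aldehyde can decarbonylate, and the alkyne is hindered on both sides (ortho-fluoroaryl, branched propargylic carbon). The 5-O-methyl group would then have to be cleaved with the tertiary alcohol, free or masked, already in the molecule.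
- Comparison: the chosen route makes the tertiary alcohol only after the Lewis-acid step and closes ring D by a catalytic reaction that does not depend on activating ring B.

**Alternative 3: Mentzer pyranone annulation of a phloroglucinol onto a chiral benzoxepinone.**
- Disconnection: C4–C4a and O1–C2, giving phloroglucinol A8 and the β-keto ester A7, which already contains ring D and C10.
- Key step: in refluxing mesitylene without catalyst the tert-butyl ester loses its tert-butyl group to give an acylketene, which acylates A8. Cyclodehydration onto the aryl ketone closes ring C and gives A6.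
- For: ring A arrives unprotected, A8 is symmetric so no regiochemistry arises, no metal is needed, and nothing asymmetric is done on advanced material. On convergence at the ring C stage it is stronger.
- Against: the difficulty is moved into A7, not removed. A7 needs its own seven-membered ring closure and its own C10 stereocentre. It also needs a benzyl ether on a tertiary alcohol, which is hard to install and can only be removed by hydrogenolysis before the side-chain alkene exists. The condensation with a hindered aryl ketone inside a seven-membered ring must compete with the coumarin mode of closure at about 165 °C. A6 then still needs selective 7-O-methylation besides the C6 chain.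
- Comparison: the chosen route reaches its key precursor in nine steps from three commodity chemicals, and its uncertainty sits in one catalytic step with a close precedent class.

Key step: step 10

Assumption 1: the (E)-alkenylboronate 22 is taken as a purchasable reagent; it is the hydroboration product of 3-methylbut-1-yne with pinacolborane.

Assumption 2: the sense of induction of the iridium catalyst on this cyclic substrate cannot be predicted with certainty. A first test settles which enantiomer of the ligand gives the 10R acid.

## Route

Step 1
Reactants: 1 2,4-dihydroxybenzaldehyde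
Product: 2 4-benzyloxy-2-hydroxybenzaldehyde
Conditions: BnBr, NaHCO3, MeCN, 80 °C
Reagents that add atoms: benzyl bromide, BrCc1ccccc1
Why: Williamson etherification; the 2-OH is held in a hydrogen bond to the aldehyde, so the weak base ionises and alkylates only the 4-OH.

Step 2
Reactants: 2 4-benzyloxy-2-hydroxybenzaldehyde
Product: 3 4-benzyloxy-2-(methoxymethoxy)benzaldehyde
Conditions: MOMCl, iPr2NEt, CH2Cl2, 0 °C to rt
Reagents that add atoms: chloromethyl methyl ether, COCCl
Why: O-alkylation of the remaining phenol with Hünig's base; the acetal should survive the basic and palladium steps ahead and leaves later under acid that does not touch the benzyl ether.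

Step 3
Reactants: 3 4-benzyloxy-2-(methoxymethoxy)benzaldehyde
Product: 4 4-benzyloxy-1-ethynyl-2-(methoxymethoxy)benzene
Conditions: MeC(O)C(N2)P(O)(OMe)2, K2CO3, MeOH, rt
Reagents that add atoms: dimethyl (1-diazo-2-oxopropyl)phosphonate, CC(=O)C(=[N+]=[N-])P(=O)(OC)OC
Why: Seyferth–Gilbert homologation with the Ohira–Bestmann reagent; methanolysis frees the diazophosphonate anion, which adds to the aldehyde, loses dimethyl phosphate and N2, and the alkylidene carbene rearranges to the terminal alkyne. Both ethers are stable to K2CO3 in MeOH.

Step 4
Reactants: 5 2,4,6-trimethoxybenzoic acid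
Product: 6 2,4,6-trimethoxybenzoyl chloride
Conditions: (COCl)2, DMF (cat.), CH2Cl2, 0 °C to rt
Reagents that add atoms: oxalyl chloride, O=C(Cl)C(=O)Cl
Why: Vilsmeier-type activation of the acid; gas evolution drives the reaction and the crude chloride is used at once.

Step 5
Reactants: 4 4-benzyloxy-1-ethynyl-2-(methoxymethoxy)benzene; 6 2,4,6-trimethoxybenzoyl chloride
Product: 7 3-[4-benzyloxy-2-(methoxymethoxy)phenyl]-1-(2,4,6-trimethoxyphenyl)prop-2-yn-1-one
Conditions: PdCl2(PPh3)2 (2 mol %), CuI (4 mol %), Et3N, THF, rt
Reagents that add atoms: none
Why: Acyl Sonogashira coupling; the C–Cl bond adds to zerovalent palladium, the copper acetylide transmetalates and reductive elimination forms the C3–C4 bond. No aqueous base is present, so the acid chloride is not hydrolysed.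

Step 6
Reactants: 7 3-[4-benzyloxy-2-(methoxymethoxy)phenyl]-1-(2,4,6-trimethoxyphenyl)prop-2-yn-1-one
Product: 8 2-[4-benzyloxy-2-(methoxymethoxy)phenyl]-3-iodo-5,7-dimethoxychromen-4-one
Conditions: ICl (1.1 equiv), CH2Cl2, −78 °C
Reagents that add atoms: iodine monochloride, ICl
Why: 6-endo-dig iodocyclisation of an ortho-methoxyaryl ynone; iodine goes to the carbon next to the carbonyl, a ring A methoxy oxygen attacks the carbon on electron-rich ring B, and chloride removes the methyl group from the oxonium ion. Attack by the acetal oxygen of ring B would need positive charge next to the carbonyl and is not expected, and one equivalent of ICl at low temperature should keep ring iodination from competing.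

Step 7
Reactants: 8 2-[4-benzyloxy-2-(methoxymethoxy)phenyl]-3-iodo-5,7-dimethoxychromen-4-one
Product: 9 2-[4-benzyloxy-2-(methoxymethoxy)phenyl]-3-ethenyl-5,7-dimethoxychromen-4-one
Conditions: Bu3SnCH=CH2, Pd(PPh3)4 (5 mol %), toluene, 100 °C
Reagents that add atoms: tributyl(ethenyl)stannane, C=C[Sn](CCCC)(CCCC)CCCC
Why: Stille coupling forms the C3–C9 bond under neutral conditions that leave the pyranone and both ethers untouched.

Step 8
Reactants: 9 2-[4-benzyloxy-2-(methoxymethoxy)phenyl]-3-ethenyl-5,7-dimethoxychromen-4-one
Product: 10 2-(4-benzyloxy-2-hydroxyphenyl)-3-ethenyl-5,7-dimethoxychromen-4-one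
Conditions: HCl (2 M aq, cat.), MeOH/THF, 40 °C
Reagents that add atoms: none
Why: Acid-catalysed acetal exchange with methanol releases the 2'-phenol; benzyl and methyl ethers and the vinyl group should be stable to dilute acid at this temperature.

Step 9
Reactants: 10 2-(4-benzyloxy-2-hydroxyphenyl)-3-ethenyl-5,7-dimethoxychromen-4-one; 11 methyl 2,3-dibromopropanoate
Product: 13 methyl 2-[5-benzyloxy-2-(3-ethenyl-5,7-dimethoxy-4-oxochromen-2-yl)phenoxy]prop-2-enoate, via bromo ester 12 (not isolated)
Conditions: K2CO3, acetone, 56 °C
Reagents that add atoms: none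
Why: O-alkylation then elimination; the phenoxide displaces the activated α-bromide of 11 (SN2 next to the ester), and bromo ester 12, whose α-hydrogen is acidified by ester and aryloxy group, loses HBr by E1cB. This forms the O–C10 bond as an ordinary phenol alkylation.

Step 10
Reactants: 13 methyl 2-[5-benzyloxy-2-(3-ethenyl-5,7-dimethoxy-4-oxochromen-2-yl)phenoxy]prop-2-enoate
Product: 14 methyl 4'-benzyloxy-5,7-dimethoxy-9,10-didehydrooxepinoflavone-10-carboxylate (ring D alkene C9=C10)
Conditions: [RuCl2(H2IMes)(=CH-C6H4-2-OiPr)] (second-generation Hoveyda–Grubbs catalyst, 10 mol %), toluene (0.005 M), 90 °C, argon purge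
Reagents that add atoms: none
Why: Ring-closing olefin metathesis: the precatalyst exchanges its benzylidene for the monosubstituted 3-vinyl group, giving a ruthenium alkylidene at C9. This adds across the acrylate C=CH2 with ruthenium on the CH2 end, and the ruthenacyclobutane collapses to C9=C10 and a ruthenium methylidene, which carries the chain with loss of ethene. The closest known reaction type is the ring-closing metathesis of 2-alkoxyacrylates to cyclic enol ether esters. Ring D closes as a seven-membered ring by alkene metathesis with the new double bond endocyclic, and the ring fixes its geometry (C3 cis to the ether oxygen). No stereocentre is formed; C10 stays trigonal until step 12. The step needs chemoselectivity among three C=C bonds: only the vinyl group can load the catalyst, the electron-poor 1,1-disubstituted acrylate reacts only intramolecularly, and the tetrasubstituted C2=C3 of the pyranone is inert. Ring closure is favoured over dimerisation because the 3-vinyl and 2'-substituents force ring B out of the pyranone plane and hold the acrylate over C3, and high dilution supports this. The argon purge removes ethene and makes the closure irreversible.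

Step 11
Reactants: 14 methyl 4'-benzyloxy-5,7-dimethoxy-9,10-didehydrooxepinoflavone-10-carboxylate
Product: 15 4'-benzyloxy-5,7-dimethoxy-9,10-didehydrooxepinoflavone-10-carboxylic acid
Conditions: LiOH·H2O, THF/H2O, rt; then 1 M HCl to pH 3, 0 °C
Reagents that add atoms: lithium hydroxide, [Li+].[OH-]
Why: Saponification at the ester carbonyl; the 2-aryl pyranone tolerates hydroxide at room temperature, and cold, mild acidification avoids hydrolysis of the enol ether. The free acid is what the hydrogenation catalyst binds.

Step 12
Reactants: 15 4'-benzyloxy-5,7-dimethoxy-9,10-didehydrooxepinoflavone-10-carboxylic acid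
Product: 16 (10R)-4'-benzyloxy-5,7-dimethoxyoxepinoflavone-10-carboxylic acid
Conditions: H2 (6 atm), [Ir(cod)(L)]B[3,5-(CF3)2C6H3]4 (1 mol %; L = 7-[bis(3,5-di-tert-butylphenyl)phosphanyl]-7'-(4-benzyl-4,5-dihydrooxazol-2-yl)-1,1'-spirobiindane with axis and oxazoline of like configuration, antipode chosen for the 10R acid), Et3N (0.5 equiv), MeOH, rt
Reagents that add atoms: none
Why: Carboxylate-directed asymmetric hydrogenation of a 2-aryloxy-3-arylacrylic acid; the carboxylate binds iridium and H2 adds syn across C9=C10 from the face chosen by the spiro phosphine–oxazoline ligand, so the catalyst sets C10 as R. The ring holds the alkene in the geometry of the (Z)-acids for which this catalyst class is known. The tetrasubstituted C2=C3 and the benzyl ether should not react with a homogeneous catalyst at this pressure.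

Step 13
Reactants: 16 (10R)-4'-benzyloxy-5,7-dimethoxyoxepinoflavone-10-carboxylic acid
Product: 18 methyl (10R)-5,4'-dihydroxy-7-methoxyoxepinoflavone-10-carboxylate, via dihydroxy acid 17 (not isolated)
Conditions: BCl3 (4 equiv), C6HMe5, CH2Cl2, −78 to 0 °C; then MeOH, 45 °C
Reagents that add atoms: methanol, CO
Why: Lewis-acid ether cleavage then Fischer esterification; BCl3 removes the benzyl group (cation trapped by pentamethylbenzene) and, through its chelate with the C4 carbonyl, only the 5-O-methyl group. The 7-OMe and the ring D ether, whose C10 is deactivated by the carboxyl group, should remain. Methanol then destroys the boron species, and the HCl set free esterifies the acid without base, so C10 cannot epimerise.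

Step 14
Reactants: 18 methyl (10R)-5,4'-dihydroxy-7-methoxyoxepinoflavone-10-carboxylate
Product: 19 (10R)-5,4'-dihydroxy-10-(2-hydroxypropan-2-yl)-7-methoxyoxepinoflavone
Conditions: MeMgBr (6 equiv), THF, −20 to 0 °C; aq NH4Cl
Reagents that add atoms: methylmagnesium bromide, C[Mg]Br
Why: Double Grignard addition to the ester; the first two equivalents form the 5- and 4'-phenoxides, and the magnesium chelate at O5/C4=O together with the 4'-phenoxide conjugated to C2 should shield the pyranone. Addition at low temperature is faster than deprotonation at C10, so the configuration should hold.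

Step 15
Reactants: 19 (10R)-5,4'-dihydroxy-10-(2-hydroxypropan-2-yl)-7-methoxyoxepinoflavone
Product: 20 (10R)-4'-acetoxy-5-hydroxy-10-(2-hydroxypropan-2-yl)-7-methoxyoxepinoflavone
Conditions: Ac2O (1.1 equiv), pyridine, CH2Cl2, 0 °C
Reagents that add atoms: acetic anhydride, CC(=O)OC(C)=O
Why: Selective O-acylation; the 5-OH is locked in its hydrogen bond to C4=O and the tertiary alcohol does not react without a nucleophilic catalyst. The acetate lowers the reactivity of ring B toward the iodination that follows.

Step 16
Reactants: 20 (10R)-4'-acetoxy-5-hydroxy-10-(2-hydroxypropan-2-yl)-7-methoxyoxepinoflavone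
Product: 21 (10R)-4'-acetoxy-5-hydroxy-10-(2-hydroxypropan-2-yl)-6-iodo-7-methoxyoxepinoflavone
Conditions: BnMe3N ICl2 (1.05 equiv), CaCO3, CH2Cl2/MeOH, rt
Reagents that add atoms: benzyltrimethylammonium dichloroiodate, C[N+](C)(C)Cc1ccccc1.Cl[I-]Cl
Why: Electrophilic aromatic iodination; in 5-hydroxy-7-alkoxyflavones the free phenol directs this reagent to C6 and not to C8, while ring B is deactivated by the acetate and the pyranone. CaCO3 takes up the HCl, so the tertiary alcohol is not ionised.

Step 17
Reactants: 21 (10R)-4'-acetoxy-5-hydroxy-10-(2-hydroxypropan-2-yl)-6-iodo-7-methoxyoxepinoflavone; 22 (E)-4,4,5,5-tetramethyl-2-(3-methylbut-1-enyl)-1,3,2-dioxaborolane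
Product: 24 (10R)-5,4'-dihydroxy-10-(2-hydroxypropan-2-yl)-7-methoxy-6-[(E)-3-methylbut-1-enyl]oxepinoflavone, via target 4'-acetate 23 (not isolated)
Conditions: Pd(OAc)2 (5 mol %), SPhos, K3PO4, dioxane/H2O, 80 °C; then K2CO3, MeOH, rt
Reagents that add atoms: none
Why: Suzuki–Miyaura coupling with retention of the E geometry of the alkenylboronate; the biaryl phosphine is chosen for the doubly ortho-substituted, electron-rich iodide. Methanolysis in the same pot then removes the 4'-acetate under conditions that should not harm the product.

## Compound list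

1 | 2,4-dihydroxybenzaldehyde | O=Cc1ccc(O)cc1O | starting material
2 | 4-benzyloxy-2-hydroxybenzaldehyde | O=Cc1ccc(OCc2ccccc2)cc1O | intermediate
3 | 4-benzyloxy-2-(methoxymethoxy)benzaldehyde | O=Cc1ccc(OCc2ccccc2)cc1OCOC | intermediate
4 | 4-benzyloxy-1-ethynyl-2-(methoxymethoxy)benzene | C#Cc1ccc(OCc2ccccc2)cc1OCOC | intermediate
5 | 2,4,6-trimethoxybenzoic acid | COc1cc(OC)c(C(=O)O)c(OC)c1 | starting material
6 | 2,4,6-trimethoxybenzoyl chloride | COc1cc(OC)c(C(=O)Cl)c(OC)c1 | intermediate
7 | 3-[4-benzyloxy-2-(methoxymethoxy)phenyl]-1-(2,4,6-trimethoxyphenyl)prop-2-yn-1-one | COCOc1cc(OCc2ccccc2)ccc1C#CC(=O)c1c(OC)cc(OC)cc1OC | intermediate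
8 | 2-[4-benzyloxy-2-(methoxymethoxy)phenyl]-3-iodo-5,7-dimethoxychromen-4-one | COCOc1cc(OCc2ccccc2)ccc1-c1oc2cc(OC)cc(OC)c2c(=O)c1I | intermediate
9 | 2-[4-benzyloxy-2-(methoxymethoxy)phenyl]-3-ethenyl-5,7-dimethoxychromen-4-one | COCOc1cc(OCc2ccccc2)ccc1-c1oc2cc(OC)cc(OC)c2c(=O)c1C=C | intermediate
10 | 2-(4-benzyloxy-2-hydroxyphenyl)-3-ethenyl-5,7-dimethoxychromen-4-one | Oc1cc(OCc2ccccc2)ccc1-c1oc2cc(OC)cc(OC)c2c(=O)c1C=C | intermediate
11 | methyl 2,3-dibromopropanoate | COC(=O)C(Br)CBr | starting material
12 | methyl 2-[5-benzyloxy-2-(3-ethenyl-5,7-dimethoxy-4-oxochromen-2-yl)phenoxy]-3-bromopropanoate (racemic, not isolated) | COC(=O)C(CBr)Oc1cc(OCc2ccccc2)ccc1-c1oc2cc(OC)cc(OC)c2c(=O)c1C=C | intermediate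
13 | methyl 2-[5-benzyloxy-2-(3-ethenyl-5,7-dimethoxy-4-oxochromen-2-yl)phenoxy]prop-2-enoate | COC(=O)C(=C)Oc1cc(OCc2ccccc2)ccc1-c1oc2cc(OC)cc(OC)c2c(=O)c1C=C | intermediate
14 | methyl 4'-benzyloxy-5,7-dimethoxy-9,10-didehydrooxepinoflavone-10-carboxylate | COC(=O)C1=Cc2c(oc3cc(OC)cc(OC)c3c2=O)-c2ccc(OCc3ccccc3)cc2O1 | intermediate
15 | 4'-benzyloxy-5,7-dimethoxy-9,10-didehydrooxepinoflavone-10-carboxylic acid | O=C(O)C1=Cc2c(oc3cc(OC)cc(OC)c3c2=O)-c2ccc(OCc3ccccc3)cc2O1 | intermediate
16 | (10R)-4'-benzyloxy-5,7-dimethoxyoxepinoflavone-10-carboxylic acid | COc1cc2oc3c(c(=O)c2c(OC)c1)C[C@H](C(=O)O)Oc1cc(OCc2ccccc2)ccc1-3 | intermediate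
17 | (10R)-5,4'-dihydroxy-7-methoxyoxepinoflavone-10-carboxylic acid (not isolated) | COc1cc2oc3c(c(=O)c2c(O)c1)C[C@H](C(=O)O)Oc1cc(O)ccc1-3 | intermediate
18 | methyl (10R)-5,4'-dihydroxy-7-methoxyoxepinoflavone-10-carboxylate | COc1cc2oc3c(c(=O)c2c(O)c1)C[C@H](C(=O)OC)Oc1cc(O)ccc1-3 | intermediate
19 | (10R)-5,4'-dihydroxy-10-(2-hydroxypropan-2-yl)-7-methoxyoxepinoflavone | COc1cc2oc3c(c(=O)c2c(O)c1)C[C@H](C(C)(C)O)Oc1cc(O)ccc1-3 | intermediate
20 | (10R)-4'-acetoxy-5-hydroxy-10-(2-hydroxypropan-2-yl)-7-methoxyoxepinoflavone | COc1cc2oc3c(c(=O)c2c(O)c1)C[C@H](C(C)(C)O)Oc1cc(OC(C)=O)ccc1-3 | intermediate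
21 | (10R)-4'-acetoxy-5-hydroxy-10-(2-hydroxypropan-2-yl)-6-iodo-7-methoxyoxepinoflavone | COc1cc2oc3c(c(=O)c2c(O)c1I)C[C@H](C(C)(C)O)Oc1cc(OC(C)=O)ccc1-3 | intermediate
22 | (E)-4,4,5,5-tetramethyl-2-(3-methylbut-1-enyl)-1,3,2-dioxaborolane | CC(C)/C=C/B1OC(C)(C)C(C)(C)O1 | starting material
23 | (10R)-4'-acetoxy-5-hydroxy-10-(2-hydroxypropan-2-yl)-7-methoxy-6-[(E)-3-methylbut-1-enyl]oxepinoflavone (not isolated) | COc1cc2oc3c(c(=O)c2c(O)c1/C=C/C(C)C)C[C@H](C(C)(C)O)Oc1cc(OC(C)=O)ccc1-3 | intermediate
24 | (10R)-5,4'-dihydroxy-10-(2-hydroxypropan-2-yl)-7-methoxy-6-[(E)-3-methylbut-1-enyl]oxepinoflavone (CNP0216454.1) | COc1cc2oc3c(c(=O)c2c(O)c1/C=C/C(C)C)C[C@H](C(C)(C)O)Oc1cc(O)ccc1-3 | target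

## Step count and least certain steps

Total step count: 17. Longest linear sequence: 16 steps (steps 1–3 and 5–17, from 1 to 24); step 4 is a one-step branch.

**Step 10 (key step).** The most likely failure is catalyst death before ring closure. The vinyl group is flanked by C4=O and the aryl ring, so loading is slow; the C4 carbonyl oxygen can chelate the new alkylidene; and the acrylate is electron-poor and 1,1-disubstituted. Intermolecular coupling through the vinyl groups would then take over. The fallback replaces metathesis by an intramolecular Heck reaction and sets out from 8. Acidic methanolysis of the acetal (HCl, MeOH/THF) should give 2-(4-benzyloxy-2-hydroxyphenyl)-3-iodo-5,7-dimethoxychromen-4-one F1. Alkylation and elimination with 11 and K2CO3 in acetone, as in step 9, should give methyl 2-[5-benzyloxy-2-(3-iodo-5,7-dimethoxy-4-oxochromen-2-yl)phenoxy]prop-2-enoate F2. With Pd(OAc)2, P(o-tol)3 and Et3N in MeCN at 80 °C, oxidative addition at C3–I, 7-endo carbopalladation onto the unsubstituted CH2 of the acrylate and syn β-hydride elimination from C9 should give 14, where the route is rejoined.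

**Step 12.** Insufficient face selectivity or slow turnover is the main risk. The β-substituent is a hindered pyranone, and the seven-membered ring restricts how the carboxylate-bound alkene can sit in the chiral pocket. The fallback uses resolution, from 15 to 16. Hydrogenation of 15 over the achiral complex [Ir(cod)(PCy3)(py)]PF6 in CH2Cl2 should give racemic 4'-benzyloxy-5,7-dimethoxyoxepinoflavone-10-carboxylic acid F3. Crystallisation with one antipode of 1-phenylethylamine (the antipode that gives the less soluble salt with the 10R acid has to be found) should give the 1-phenylethylammonium salt of the 10R acid F4. Acidification returns 16.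

**Step 9.** Premature loss of HBr from the dibromo ester, followed by conjugate addition of the hindered phenoxide at the wrong carbon, would give the 3-aryloxy isomer or double addition. The fallback builds the acrylate by O–H insertion and olefination, from 10 to 13. Rh2(OAc)4-catalysed insertion of the carbene from methyl 2-diazo-2-(dimethoxyphosphoryl)acetate into the phenol O–H bond (toluene, 80 °C) should give methyl 2-[5-benzyloxy-2-(3-ethenyl-5,7-dimethoxy-4-oxochromen-2-yl)phenoxy]-2-(dimethoxyphosphoryl)acetate F5. A Horner–Wadsworth–Emmons reaction with aqueous formaldehyde and K2CO3 then gives 13.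

**Step 13.** Opening of the ring D ether by the Lewis acid (chloride attack at C10 after boron chelation between carboxyl and ether oxygen) or C-benzylation of ring A could erode the material. The fallback separates the three operations and avoids boron halides, from 16 to 18. Fischer esterification (MeOH, H2SO4 cat.) should give methyl (10R)-4'-benzyloxy-5,7-dimethoxyoxepinoflavone-10-carboxylate F6. Hydrogenolysis (H2, Pd/C, EtOAc), possible here because the side-chain alkene is not yet present, should give methyl (10R)-4'-hydroxy-5,7-dimethoxyoxepinoflavone-10-carboxylate F7. Chelation-controlled demethylation of the 5-OMe with MgI2·OEt2 in THF at 50 °C then gives 18.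

**Step 5.** Acyl transfer to the hindered, electron-rich acid chloride may be slow, so that oxidative dimerisation of the alkyne or decarbonylation competes. The fallback makes the C3–C4 bond by carbonyl addition, from 4 to 7. Deprotonation of 4 with n-BuLi (THF, −78 °C) and addition to commercial 2,4,6-trimethoxybenzaldehyde should give 3-[4-benzyloxy-2-(methoxymethoxy)phenyl]-1-(2,4,6-trimethoxyphenyl)prop-2-yn-1-ol F8. Oxidation with MnO2 in CH2Cl2 gives 7.

## Further compounds

F1 | step 10 | 2-(4-benzyloxy-2-hydroxyphenyl)-3-iodo-5,7-dimethoxychromen-4-one | Oc1cc(OCc2ccccc2)ccc1-c1oc2cc(OC)cc(OC)c2c(=O)c1I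
F2 | step 10 | methyl 2-[5-benzyloxy-2-(3-iodo-5,7-dimethoxy-4-oxochromen-2-yl)phenoxy]prop-2-enoate | COC(=O)C(=C)Oc1cc(OCc2ccccc2)ccc1-c1oc2cc(OC)cc(OC)c2c(=O)c1I
F3 | step 12 | racemic 4'-benzyloxy-5,7-dimethoxyoxepinoflavone-10-carboxylic acid | COc1cc2oc3c(c(=O)c2c(OC)c1)CC(C(=O)O)Oc1cc(OCc2ccccc2)ccc1-3
F4 | step 12 | 1-phenylethylammonium (10R)-4'-benzyloxy-5,7-dimethoxyoxepinoflavone-10-carboxylate (amine stereochemistry not shown) | CC([NH3+])c1ccccc1.COc1cc2oc3c(c(=O)c2c(OC)c1)C[C@H](C(=O)[O-])Oc1cc(OCc2ccccc2)ccc1-3
F5 | step 9 | methyl 2-[5-benzyloxy-2-(3-ethenyl-5,7-dimethoxy-4-oxochromen-2-yl)phenoxy]-2-(dimethoxyphosphoryl)acetate (racemic) | COC(=O)C(Oc1cc(OCc2ccccc2)ccc1-c1oc2cc(OC)cc(OC)c2c(=O)c1C=C)P(=O)(OC)OC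
F6 | step 13 | methyl (10R)-4'-benzyloxy-5,7-dimethoxyoxepinoflavone-10-carboxylate | COc1cc2oc3c(c(=O)c2c(OC)c1)C[C@H](C(=O)OC)Oc1cc(OCc2ccccc2)ccc1-3
F7 | step 13 | methyl (10R)-4'-hydroxy-5,7-dimethoxyoxepinoflavone-10-carboxylate | COc1cc2oc3c(c(=O)c2c(OC)c1)C[C@H](C(=O)OC)Oc1cc(O)ccc1-3
F8 | step 5 | 3-[4-benzyloxy-2-(methoxymethoxy)phenyl]-1-(2,4,6-trimethoxyphenyl)prop-2-yn-1-ol (racemic) | COCOc1cc(OCc2ccccc2)ccc1C#CC(O)c1c(OC)cc(OC)cc1OC
A1 | alternative 1 | (10R)-5-hydroxy-10-(2-hydroxypropan-2-yl)-7-methoxy-4'-(methoxymethoxy)oxepinoflavone | COc1cc2oc3c(c(=O)c2c(O)c1)C[C@H](C(C)(C)O)Oc1cc(OCOC)ccc1-3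
A2 | alternative 1 | (2,6-dihydroxy-4-methoxyphenyl)[(5R)-2-[2-fluoro-4-(methoxymethoxy)phenyl]-5-(2-hydroxypropan-2-yl)-4,5-dihydrofuran-3-yl]methanone | COc1cc(O)c(C(=O)C2=C(c3ccc(OCOC)cc3F)O[C@@H](C(C)(C)O)C2)c(O)c1
A3 | alternative 2 | 2-(4-benzyloxy-2-fluorophenyl)-5,7-dimethoxy-3-[[(4R)-2,2,5,5-tetramethyl-1,3-dioxolan-4-yl]methyl]chromen-4-one | COc1cc(OC)c2c(=O)c(C[C@H]3OC(C)(C)OC3(C)C)c(-c3ccc(OCc4ccccc4)cc3F)oc2c1
A4 | alternative 2 | (4R)-4-[3-(4-benzyloxy-2-fluorophenyl)prop-2-ynyl]-2,2,5,5-tetramethyl-1,3-dioxolane | Fc1cc(OCc2ccccc2)ccc1C#CC[C@H]1OC(C)(C)OC1(C)C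
A5 | alternative 2 | 2-hydroxy-4,6-dimethoxybenzaldehyde | COc1cc(O)c(C=O)c(OC)c1
A6 | alternative 3 | (10R)-4'-benzyloxy-10-(2-benzyloxypropan-2-yl)-5,7-dihydroxyoxepinoflavone | Oc1cc2oc3c(c(=O)c2c(O)c1)C[C@H](C(C)(C)OCc1ccccc1)Oc1cc(OCc2ccccc2)ccc1-3
A7 | alternative 3 | tert-butyl (2R)-8-benzyloxy-2-(2-benzyloxypropan-2-yl)-5-oxo-2,3,4,5-tetrahydro-1-benzoxepine-4-carboxylate (C4 epimers) | CC(C)(C)OC(=O)C1C[C@H](C(C)(C)OCc2ccccc2)Oc2cc(OCc3ccccc3)ccc2C1=O
A8 | alternative 3 | phloroglucinol (benzene-1,3,5-triol) | Oc1cc(O)cc(O)c1
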